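**Retrosynthetic overview**
- The aryl ketone is unveiled last, by oxidation of a carbinol and desilylation. The C4 centre is therefore fixed (trans to C3) before it becomes enolisable, and trans is also the more stable arrangement.
- The tetrahydrofuran, the only ring, is closed by a 5-exo-tet O-alkylation: the benzylic hydroxyl displaces a primary tosylate, so the benzylic configuration is retained.
- The C4–C(aryl) bond comes from an aldol reaction of a cis-4,5-disubstituted γ-butyrolactone enolate with 3,4,5-trimethoxybenzaldehyde, on the face opposite both substituents.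
- The lactone comes from oxidative cleavage of an allyl group. The C2/C3 relationship comes from an anti-selective dianion allylation of a β-hydroxy ester.
- The first stereocentre comes from ketoreductase reduction of an achiral β-keto ester. Ring order: lactol/lactone first, opened to a diol, then re-closed as the cyclic ether.

Assumption: the β-keto ester is bought, the ketoreductase is an (R)-selective enzyme taken from a commercial screening panel, and mixtures at the lactol carbon and at the carbinol carbon made in the aldol step are carried on because both centres are removed later.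

**Step 1**
Reactants: 1 ethyl 3-(3,4-dimethoxyphenyl)-3-oxopropanoate
Product: 2 ethyl (3R)-3-(3,4-dimethoxyphenyl)-3-hydroxypropanoate
Conditions: ketoreductase (R-selective KRED, an NADPH-dependent alcohol dehydrogenase), NADP+ (cat.), i-PrOH (10% v/v), KH2PO4/K2HPO4 buffer pH 7.0, 30 °C
Reagents that add atoms: none
Why: Enzymatic asymmetric ketone reduction, in which the ketoreductase passes hydride from NADPH (recycled by isopropanol) to one face of the achiral aryl ketone and so sets the first stereocentre (R, the future C2) in high ee.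

**Step 2**
Reactants: 2 ethyl (3R)-3-(3,4-dimethoxyphenyl)-3-hydroxypropanoate; 3 allyl bromide
Product: 5 ethyl (2S)-2-[(R)-(3,4-dimethoxyphenyl)(hydroxy)methyl]pent-4-enoate, via dilithium dianion 4 (not isolated)
Conditions: LiN(i-Pr)2 (2.2 equiv), THF, −78 → −20 °C; then allyl bromide, DMPU, −78 → −10 °C
Reagents that add atoms: allyl bromide (3), C=CCBr
Why: Fráter–Seebach alkylation, in which the chelated lithium alkoxide–enolate is allylated on the face away from the aryl group to give the anti (2S,3R) product that carries the future cis C2/C3 relationship.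

**Step 3**
Reactants: 5 ethyl (2S)-2-[(R)-(3,4-dimethoxyphenyl)(hydroxy)methyl]pent-4-enoate
Product: 6 (1R,2R)-1-(3,4-dimethoxyphenyl)-2-(prop-2-en-1-yl)propane-1,3-diol
Conditions: LiAlH4, THF, 0 °C
Reagents that add atoms: none
Why: Hydride reduction of the ester to the primary alcohol, which leaves the alkene and both stereocentres untouched.

**Step 4**
Reactants: 6 (1R,2R)-1-(3,4-dimethoxyphenyl)-2-(prop-2-en-1-yl)propane-1,3-diol
Product: 7 (1R,2R)-2-[(tert-butyldimethylsilyloxy)methyl]-1-(3,4-dimethoxyphenyl)pent-4-en-1-ol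
Conditions: TBSCl (1.05 equiv), imidazole, CH2Cl2, 0 °C
Reagents that add atoms: tert-butyldimethylsilyl chloride (TBSCl), CC(C)(C)[Si](C)(C)Cl
Why: Selective silyl ether formation, since the primary hydroxyl reacts much faster than the hindered secondary benzylic one.

**Step 5**
Reactants: 7 (1R,2R)-2-[(tert-butyldimethylsilyloxy)methyl]-1-(3,4-dimethoxyphenyl)pent-4-en-1-ol
Product: 10 (4R,5R)-4-[(tert-butyldimethylsilyloxy)methyl]-5-(3,4-dimethoxyphenyl)tetrahydrofuran-2-ol (anomer mixture), via triol 8 (not isolated), via hydroxy aldehyde 9 (not isolated)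
Conditions: OsO4 (2 mol %), NaIO4 (4 equiv), 2,6-lutidine, 1,4-dioxane/H2O 3:1, rt
Reagents that add atoms: osmium tetroxide, O=[Os](=O)(=O)=O; sodium periodate, [Na+].[O-]I(=O)(=O)=O; water, O
Why: Lemieux–Johnson oxidation (dihydroxylation then periodate glycol cleavage) removes the terminal carbon, and the 4-hydroxy aldehyde closes at once to the five-membered lactol without touching an existing stereocentre.

**Step 6**
Reactants: 10 (4R,5R)-4-[(tert-butyldimethylsilyloxy)methyl]-5-(3,4-dimethoxyphenyl)tetrahydrofuran-2-ol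
Product: 11 (4R,5R)-4-[(tert-butyldimethylsilyloxy)methyl]-5-(3,4-dimethoxyphenyl)dihydrofuran-2(3H)-one
Conditions: TEMPO (10 mol %), PhI(OAc)2, CH2Cl2, rt
Reagents that add atoms: none
Why: Oxoammonium (TEMPO)-mediated oxidation of the lactol to the lactone under mild conditions that spare the electron-rich arene and the silyl ether.

**Step 7**
Reactants: 11 (4R,5R)-4-[(tert-butyldimethylsilyloxy)methyl]-5-(3,4-dimethoxyphenyl)dihydrofuran-2(3H)-one; 12 3,4,5-trimethoxybenzaldehyde
Product: 14 (3R,4R,5R)-4-[(tert-butyldimethylsilyloxy)methyl]-5-(3,4-dimethoxyphenyl)-3-[hydroxy(3,4,5-trimethoxyphenyl)methyl]dihydrofuran-2(3H)-one (both carbinol epimers), via lithium enolate 13 (not isolated)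
Conditions: LiN(i-Pr)2 (1.1 equiv), THF, −78 °C; then 3,4,5-trimethoxybenzaldehyde, −78 °C
Reagents that add atoms: 3,4,5-trimethoxybenzaldehyde (12), COc1cc(C=O)cc(OC)c1OC
Why: Aldol addition of the lactone lithium enolate, in which the aldehyde adds to the face opposite the cis C4 and C5 substituents and so sets C3 (future C4 of the target) trans, while the carbinol mixture is erased in step 10.

**Step 8**
Reactants: 14 (3R,4R,5R)-4-[(tert-butyldimethylsilyloxy)methyl]-5-(3,4-dimethoxyphenyl)-3-[hydroxy(3,4,5-trimethoxyphenyl)methyl]dihydrofuran-2(3H)-one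
Product: 15 (1R,2R,3S)-2-[(tert-butyldimethylsilyloxy)methyl]-1-(3,4-dimethoxyphenyl)-3-[hydroxy(3,4,5-trimethoxyphenyl)methyl]butane-1,4-diol (both carbinol epimers)
Conditions: LiBH4, THF, 0 °C → rt
Reagents that add atoms: none
Why: Hydride reduction of the lactone to the 1,4-diol with a mild, weakly basic borohydride that keeps retro-aldol and silyl loss down and touches no stereocentre.

**Step 9**
Reactants: 15 (1R,2R,3S)-2-[(tert-butyldimethylsilyloxy)methyl]-1-(3,4-dimethoxyphenyl)-3-[hydroxy(3,4,5-trimethoxyphenyl)methyl]butane-1,4-diol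
Product: 17 [(3S,4R,5R)-4-[(tert-butyldimethylsilyloxy)methyl]-5-(3,4-dimethoxyphenyl)tetrahydrofuran-3-yl](3,4,5-trimethoxyphenyl)methanol (both carbinol epimers), via primary tosylate 16 (not isolated)
Conditions: TsCl (1.05 equiv), DMAP (cat.), pyridine, 0 °C → rt; then 50 °C
Reagents that add atoms: none
Why: Selective sulfonylation of the only primary hydroxyl followed by intramolecular Williamson etherification (5-exo-tet) by the C1 benzylic hydroxyl, which keeps the benzylic configuration because its C–O bond is never broken, whereas closure by the other secondary hydroxyl would need a four-membered ring.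

**Step 10**
Reactants: 17 [(3S,4R,5R)-4-[(tert-butyldimethylsilyloxy)methyl]-5-(3,4-dimethoxyphenyl)tetrahydrofuran-3-yl](3,4,5-trimethoxyphenyl)methanol
Product: 18 [(3S,4R,5R)-4-[(tert-butyldimethylsilyloxy)methyl]-5-(3,4-dimethoxyphenyl)tetrahydrofuran-3-yl](3,4,5-trimethoxyphenyl)methanone
Conditions: Dess–Martin periodinane, pyridine, CH2Cl2, 0 °C → rt
Reagents that add atoms: none
Why: Dess–Martin oxidation of the secondary benzylic alcohol to the aryl ketone merges both carbinol epimers into one compound whose now enolisable C3 already has the more stable trans arrangement.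

**Step 11**
Reactants: 18 [(3S,4R,5R)-4-[(tert-butyldimethylsilyloxy)methyl]-5-(3,4-dimethoxyphenyl)tetrahydrofuran-3-yl](3,4,5-trimethoxyphenyl)methanone
Product: 19 [(3S,4R,5R)-5-(3,4-dimethoxyphenyl)-4-(hydroxymethyl)tetrahydrofuran-3-yl](3,4,5-trimethoxyphenyl)methanone (CNP0271206.1)
Conditions: HF·pyridine, pyridine/THF, 0 °C → rt
Reagents that add atoms: none
Why: Fluoride-driven silyl ether cleavage under buffered, nearly neutral conditions that avoid both acid epimerisation at the benzylic ether carbon and base-induced retro-oxa-Michael opening.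

**Compound list**
1 | ethyl 3-(3,4-dimethoxyphenyl)-3-oxopropanoate | CCOC(=O)CC(=O)c1ccc(OC)c(OC)c1 | starting material
2 | ethyl (3R)-3-(3,4-dimethoxyphenyl)-3-hydroxypropanoate | CCOC(=O)C[C@@H](O)c1ccc(OC)c(OC)c1 | intermediate
3 | allyl bromide | C=CCBr | starting material
4 | dilithium alkoxide–enolate of 2 (chelated dianion, enolate O–Li cis to C3) | [Li+].[Li+].CCO/C([O-])=C/[C@@H]([O-])c1ccc(OC)c(OC)c1 | intermediate
5 | ethyl (2S)-2-[(R)-(3,4-dimethoxyphenyl)(hydroxy)methyl]pent-4-enoate (anti) | CCOC(=O)[C@@H](CC=C)[C@@H](O)c1ccc(OC)c(OC)c1 | intermediate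
6 | (1R,2R)-1-(3,4-dimethoxyphenyl)-2-(prop-2-en-1-yl)propane-1,3-diol | OC[C@@H](CC=C)[C@@H](O)c1ccc(OC)c(OC)c1 | intermediate
7 | (1R,2R)-2-[(tert-butyldimethylsilyloxy)methyl]-1-(3,4-dimethoxyphenyl)pent-4-en-1-ol | CC(C)(C)[Si](C)(C)OC[C@@H](CC=C)[C@@H](O)c1ccc(OC)c(OC)c1 | intermediate
8 | (1R,2R)-2-[(tert-butyldimethylsilyloxy)methyl]-1-(3,4-dimethoxyphenyl)pentane-1,4,5-triol (both C4 epimers) | CC(C)(C)[Si](C)(C)OC[C@@H](CC(O)CO)[C@@H](O)c1ccc(OC)c(OC)c1 | intermediate
9 | (3R,4R)-3-[(tert-butyldimethylsilyloxy)methyl]-4-(3,4-dimethoxyphenyl)-4-hydroxybutanal | CC(C)(C)[Si](C)(C)OC[C@@H](CC=O)[C@@H](O)c1ccc(OC)c(OC)c1 | intermediate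
10 | (4R,5R)-4-[(tert-butyldimethylsilyloxy)methyl]-5-(3,4-dimethoxyphenyl)tetrahydrofuran-2-ol (anomer mixture; aryl and silyloxymethyl cis) | COc1ccc([C@@H]2OC(O)C[C@@H]2CO[Si](C)(C)C(C)(C)C)cc1OC | intermediate
11 | (4R,5R)-4-[(tert-butyldimethylsilyloxy)methyl]-5-(3,4-dimethoxyphenyl)dihydrofuran-2(3H)-one (cis) | COc1ccc([C@@H]2OC(=O)C[C@@H]2CO[Si](C)(C)C(C)(C)C)cc1OC | intermediate
12 | 3,4,5-trimethoxybenzaldehyde | COc1cc(C=O)cc(OC)c1OC | starting material
13 | lithium enolate of lactone 11 | [Li+].COc1ccc([C@@H]2OC([O-])=C[C@@H]2CO[Si](C)(C)C(C)(C)C)cc1OC | intermediate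
14 | (3R,4R,5R)-4-[(tert-butyldimethylsilyloxy)methyl]-5-(3,4-dimethoxyphenyl)-3-[hydroxy(3,4,5-trimethoxyphenyl)methyl]dihydrofuran-2(3H)-one (both carbinol epimers; C3 group trans to the C4 and C5 groups) | COc1ccc([C@@H]2OC(=O)[C@@H](C(O)c3cc(OC)c(OC)c(OC)c3)[C@@H]2CO[Si](C)(C)C(C)(C)C)cc1OC | intermediate
15 | (1R,2R,3S)-2-[(tert-butyldimethylsilyloxy)methyl]-1-(3,4-dimethoxyphenyl)-3-[hydroxy(3,4,5-trimethoxyphenyl)methyl]butane-1,4-diol (both carbinol epimers) | COc1ccc([C@H](O)[C@@H](CO[Si](C)(C)C(C)(C)C)[C@@H](CO)C(O)c2cc(OC)c(OC)c(OC)c2)cc1OC | intermediate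
16 | primary (C4–O) p-toluenesulfonate of triol 15 | COc1ccc([C@H](O)[C@@H](CO[Si](C)(C)C(C)(C)C)[C@@H](COS(=O)(=O)c2ccc(C)cc2)C(O)c2cc(OC)c(OC)c(OC)c2)cc1OC | intermediate
17 | [(3S,4R,5R)-4-[(tert-butyldimethylsilyloxy)methyl]-5-(3,4-dimethoxyphenyl)tetrahydrofuran-3-yl](3,4,5-trimethoxyphenyl)methanol (both carbinol epimers) | COc1ccc([C@@H]2OC[C@@H](C(O)c3cc(OC)c(OC)c(OC)c3)[C@@H]2CO[Si](C)(C)C(C)(C)C)cc1OC | intermediate
18 | [(3S,4R,5R)-4-[(tert-butyldimethylsilyloxy)methyl]-5-(3,4-dimethoxyphenyl)tetrahydrofuran-3-yl](3,4,5-trimethoxyphenyl)methanone | COc1ccc([C@@H]2OC[C@@H](C(=O)c3cc(OC)c(OC)c(OC)c3)[C@@H]2CO[Si](C)(C)C(C)(C)C)cc1OC | intermediate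
19 | [(3S,4R,5R)-5-(3,4-dimethoxyphenyl)-4-(hydroxymethyl)tetrahydrofuran-3-yl](3,4,5-trimethoxyphenyl)methanone (aryl and CH2OH cis, CH2OH and aroyl trans) | COc1ccc([C@@H]2OC[C@@H](C(=O)c3cc(OC)c(OC)c(OC)c3)[C@@H]2CO)cc1OC | target

**Totals**
Total step count: 11. Longest linear sequence: 11 steps (1 → 19).

**Steps most likely to fail, with fallbacks**

Step 2 (dianion allylation). The risks are retro-aldol of the dianion, O-allylation and eroded anti-selectivity. The fallback sets out from 1. It is C-allylated with allyl bromide 3 and K2CO3 in acetone to racemic, configurationally labile ethyl 2-(3,4-dimethoxybenzoyl)pent-4-enoate F1. F1 is then reduced by an anti-selective ketoreductase under dynamic kinetic resolution (NADP+, i-PrOH, buffer pH 7–8), which sets both centres in one enzymatic step. The fallback comes back to the route at 5.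

Step 7 (lactone aldol). The risks are retro-aldol on quench, dehydration to the benzylidene lactone and incomplete facial control. The fallback sets out from 11. Its lithium enolate (2.2 equiv LiN(i-Pr)2) is acylated with methyl 3,4,5-trimethoxybenzoate in a crossed Claisen condensation. This gives (3R,4R,5R)-4-[(tert-butyldimethylsilyloxy)methyl]-5-(3,4-dimethoxyphenyl)-3-(3,4,5-trimethoxybenzoyl)dihydrofuran-2(3H)-one F2, whose doubly activated C3 settles trans to C4 under thermodynamic control. Only the ketone is then reduced with NaBH4 in MeOH at −20 °C. The fallback comes back at 14.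

Step 9 (tosylation and ring closure with three free hydroxyls). The risks are over-sulfonylation and ionisation at a benzylic carbinol. The fallback sets out from 14.
- The carbinol is silylated (TBSOTf, 2,6-lutidine, CH2Cl2, −78 °C) to the bis-silyl lactone (3R,4R,5R)-4-[(tert-butyldimethylsilyloxy)methyl]-3-[(tert-butyldimethylsilyloxy)(3,4,5-trimethoxyphenyl)methyl]-5-(3,4-dimethoxyphenyl)dihydrofuran-2(3H)-one F3.
- LiBH4 reduction gives (1R,2R,3S)-2-[(tert-butyldimethylsilyloxy)methyl]-3-[(tert-butyldimethylsilyloxy)(3,4,5-trimethoxyphenyl)methyl]-1-(3,4-dimethoxyphenyl)butane-1,4-diol F4.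
- The primary hydroxyl is tosylated (TsCl, pyridine) to the primary p-toluenesulfonate of F4, F5.
- KOt-Bu in THF at 0 °C closes the ring to (2R,3R,4S)-3-[(tert-butyldimethylsilyloxy)methyl]-4-[(tert-butyldimethylsilyloxy)(3,4,5-trimethoxyphenyl)methyl]-2-(3,4-dimethoxyphenyl)tetrahydrofuran F6.
- HF·pyridine removes both silyl groups to give [(3S,4R,5R)-5-(3,4-dimethoxyphenyl)-4-(hydroxymethyl)tetrahydrofuran-3-yl](3,4,5-trimethoxyphenyl)methanol F7.
- Activated MnO2 in CH2Cl2 oxidises only the benzylic alcohol.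

The fallback comes back at the target 19.

**Further compounds**
F1 | step 2 | ethyl 2-(3,4-dimethoxybenzoyl)pent-4-enoate (racemic) | CCOC(=O)C(CC=C)C(=O)c1ccc(OC)c(OC)c1
F2 | step 7 | (3R,4R,5R)-4-[(tert-butyldimethylsilyloxy)methyl]-5-(3,4-dimethoxyphenyl)-3-(3,4,5-trimethoxybenzoyl)dihydrofuran-2(3H)-one | COc1ccc([C@@H]2OC(=O)[C@@H](C(=O)c3cc(OC)c(OC)c(OC)c3)[C@@H]2CO[Si](C)(C)C(C)(C)C)cc1OC
F3 | step 9 | (3R,4R,5R)-4-[(tert-butyldimethylsilyloxy)methyl]-3-[(tert-butyldimethylsilyloxy)(3,4,5-trimethoxyphenyl)methyl]-5-(3,4-dimethoxyphenyl)dihydrofuran-2(3H)-one (both silyloxy-carbon epimers) | COc1ccc([C@@H]2OC(=O)[C@@H](C(O[Si](C)(C)C(C)(C)C)c3cc(OC)c(OC)c(OC)c3)[C@@H]2CO[Si](C)(C)C(C)(C)C)cc1OC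
F4 | step 9 | (1R,2R,3S)-2-[(tert-butyldimethylsilyloxy)methyl]-3-[(tert-butyldimethylsilyloxy)(3,4,5-trimethoxyphenyl)methyl]-1-(3,4-dimethoxyphenyl)butane-1,4-diol | COc1ccc([C@H](O)[C@@H](CO[Si](C)(C)C(C)(C)C)[C@@H](CO)C(O[Si](C)(C)C(C)(C)C)c2cc(OC)c(OC)c(OC)c2)cc1OC
F5 | step 9 | primary (C4–O) p-toluenesulfonate of F4 | COc1ccc([C@H](O)[C@@H](CO[Si](C)(C)C(C)(C)C)[C@@H](COS(=O)(=O)c2ccc(C)cc2)C(O[Si](C)(C)C(C)(C)C)c2cc(OC)c(OC)c(OC)c2)cc1OC
F6 | step 9 | (2R,3R,4S)-3-[(tert-butyldimethylsilyloxy)methyl]-4-[(tert-butyldimethylsilyloxy)(3,4,5-trimethoxyphenyl)methyl]-2-(3,4-dimethoxyphenyl)tetrahydrofuran | COc1ccc([C@@H]2OC[C@@H](C(O[Si](C)(C)C(C)(C)C)c3cc(OC)c(OC)c(OC)c3)[C@@H]2CO[Si](C)(C)C(C)(C)C)cc1OC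
F7 | step 9 | [(3S,4R,5R)-5-(3,4-dimethoxyphenyl)-4-(hydroxymethyl)tetrahydrofuran-3-yl](3,4,5-trimethoxyphenyl)methanol (both carbinol epimers) | COc1ccc([C@@H]2OC[C@@H](C(O)c3cc(OC)c(OC)c(OC)c3)[C@@H]2CO)cc1OC
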